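**Retrosynthetic overview**
1. The target is (2S)-5,7-dihydroxy-8-prenyl-4'-prenyloxyflavanone. The last step only removes two silyl groups, from O5 and O7.
2. The pyranone C ring is cut at C4–C4a and O1–C2. This gives a 2-prenylphloroglucinol in which only O1 is free (6) and (E)-4-prenyloxycinnamoyl chloride (11). They are joined as a [3+3] union in one flask: C4–C4a first by magnesium-templated ortho-acylation, then O1–C2 by catalytic asymmetric oxa-Michael closure.
3. Enabling feature: O1–C8a=C4a of ring A is an enol-type O,C-1,3-bis-nucleophile, and its carbon is activated by O1, O5 and O7. C4(=O)–C3=C2 is the matching 1,3-bis-electrophile because C2 is β to the C4 carbonyl. The C8 prenyl group blocks the other ortho carbon and marks O1.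
4. Phenol 6 comes from phloroglucinol by bis-silylation, O-tert-prenylation and aromatic Claisen [3,3] rearrangement. The rearrangement places the prenyl group next to the only free OH by construction.
5. Ring order: rings A and B are bought. Ring C is the only ring formed (step 7).

Key step: step 7

Assumption: one of the two pseudoenantiomeric cinchona thioureas in step 7 is taken to deliver the (2S) product. The choice between them is fixed in a first screen.
Remark: flavanone numbering (O1, C2, C3, C4, C4a, C5–C8, C8a) is also used for these atoms in the precursors.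

**Step 1**
Reactants: 1 phloroglucinol
Product: 2 3,5-bis[(tert-butyldimethylsilyl)oxy]phenol
Conditions: TBSCl (2.0 equiv), imidazole, DMF, 0 °C → rt; chromatography (mono- and tris-ethers recycled)
Reagents that add atoms: tert-butyldimethylsilyl chloride CC(C)(C)[Si](C)(C)Cl
Why: Phenol silylation with TBSCl/imidazole; the three OH groups of 1 are equivalent, so no regiochemical question arises and two equivalents should make the bis-ether the main part of a separable statistical mixture.

**Step 2**
Reactants: 3 2-methylbut-3-en-2-ol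
Product: 4 tert-butyl 2-methylbut-3-en-2-yl carbonate
Conditions: n-BuLi (1.0 equiv), THF, −78 → 0 °C; Boc2O, 0 °C → rt; aq. work-up
Reagents that add atoms: di-tert-butyl dicarbonate CC(C)(C)OC(=O)OC(=O)OC(C)(C)C
Why: Alkoxycarbonylation of a lithium alkoxide; the hindered tertiary allylic alcohol is deprotonated first and then attacks one carbonyl of Boc2O.

**Step 3**
Reactants: 2 3,5-bis[(tert-butyldimethylsilyl)oxy]phenol; 4 tert-butyl 2-methylbut-3-en-2-yl carbonate
Product: 5 1,3-bis[(tert-butyldimethylsilyl)oxy]-5-[(2-methylbut-3-en-2-yl)oxy]benzene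
Conditions: Pd(PPh3)4 (2 mol %), THF, 0 °C, short reaction time
Reagents that add atoms: none
Why: Tsuji–Trost-type decarboxylative O-allylation; the phenoxide should attack the 1,1-dimethyl-π-allylpalladium cation kinetically at its more substituted terminus, and the neutral medium spares the aryl silyl ethers.

**Step 4**
Reactants: 5 1,3-bis[(tert-butyldimethylsilyl)oxy]-5-[(2-methylbut-3-en-2-yl)oxy]benzene
Product: 6 3,5-bis[(tert-butyldimethylsilyl)oxy]-2-(3-methylbut-2-en-1-yl)phenol
Conditions: toluene, 110 °C
Reagents that add atoms: none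
Why: Aromatic Claisen rearrangement ([3,3]), accelerated by the gem-dimethyl group and the electron-rich ring; the two ortho carbons are equivalent, allyl inversion turns the 1,1-dimethylallyl ether into a prenyl group, and rearomatisation leaves the only free OH next to it.

**Step 5**
Reactants: 7 methyl (E)-4-hydroxycinnamate; 8 prenyl bromide
Product: 9 methyl (E)-3-{4-[(3-methylbut-2-en-1-yl)oxy]phenyl}prop-2-enoate
Conditions: K2CO3, acetone, reflux
Reagents that add atoms: none
Why: Williamson ether synthesis; the phenoxide displaces the primary allylic bromide in SN2 fashion and the alkene geometry is untouched.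

**Step 6**
Reactants: 9 methyl (E)-3-{4-[(3-methylbut-2-en-1-yl)oxy]phenyl}prop-2-enoate
Product: 11 (E)-3-{4-[(3-methylbut-2-en-1-yl)oxy]phenyl}prop-2-enoyl chloride, via sodium carboxylate 10 (not isolated)
Conditions: NaOSiMe3 (1.0 equiv), THF, rt; evaporate; (COCl)2 (1.1 equiv), DMF (cat.), toluene, 0 °C → rt; filter under argon, use as toluene solution
Reagents that add atoms: sodium trimethylsilanolate C[Si](C)(C)[O-].[Na+] (Na, found only in 10); oxalyl chloride O=C(Cl)C(=O)Cl (Cl)
Why: Silanolate ester cleavage gives the dry sodium carboxylate, which is converted by oxalyl chloride/DMF (Vilsmeier-type activation) into the acid chloride with NaCl instead of HCl as by-product, so the prenyl ether and its alkene never meet acid.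

**Step 7**
Reactants: 6 3,5-bis[(tert-butyldimethylsilyl)oxy]-2-(3-methylbut-2-en-1-yl)phenol; 11 (E)-3-{4-[(3-methylbut-2-en-1-yl)oxy]phenyl}prop-2-enoyl chloride
Product: 14 (2S)-5,7-bis[(tert-butyldimethylsilyl)oxy]-8-(3-methylbut-2-en-1-yl)-2-{4-[(3-methylbut-2-en-1-yl)oxy]phenyl}chroman-4-one, via bromomagnesium phenolate 12 (not isolated), via 2'-hydroxychalcone 13 (not isolated)
Conditions: EtMgBr (1.0 equiv), Et2O, 0 °C; Et2O replaced by toluene; 11 (1.0 equiv), 0 °C → rt; then 1,4-dioxane (3 equiv), the 3,5-bis(trifluoromethyl)phenyl thiourea of either 9-amino(9-deoxy)epi-quinidine or 9-amino(9-deoxy)epi-quinine (10 mol %, pseudoenantiomer as required for (2S)-14), 0 °C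
Reagents that add atoms: ethylmagnesium bromide CC[Mg]Br (Mg and Br, found only in 12)
Why: Phenolate 12 binds the acyl chloride at magnesium, and its only free ortho carbon (C4a) attacks the acyl carbon through a six-membered cyclic array (ortho-specific acylation of aryloxymagnesium bromides with α,β-unsaturated acyl chlorides, a coordinated Friedel–Crafts acylation), which forms C4–C4a and gives chalcone 13 after tautomerisation. While magnesium bridges O1 and the C4 carbonyl oxygen the styryl arm points away from O1, so no racemic closure should occur until dioxane precipitates MgBrCl and frees the phenol. The bifunctional catalyst then closes the pyranone C ring by a 6-endo-trig intramolecular oxa-Michael addition of O1 to C2, the closest known type being the cinchona- and cinchona-thiourea-catalysed cyclisation of 2'-hydroxychalcones and o-enoylphenols to flavanones and chromanones. C2 is controlled by the catalyst: the thiourea N–H bonds hold the C4 carbonyl, the quinuclidine takes the O1 proton and delivers the phenoxide to the Si face of C2, and the quinuclidinium ion protonates C3. Site selectivity rests on the substrate: the C8 prenyl group blocks the second ortho carbon, C6 lies between two OTBS groups out of reach of the template, 1,2-attack through a six-membered array is preferred to 1,4-attack through an eight-membered one, and O5 is silylated so that only O1 next to the prenyl group can close the ring (8-prenyl, not 6-prenyl). The bulky 5-OTBS group twists the aroyl unit out of conjugation, which should raise the reactivity of the p-alkoxy-deactivated enone and shift the equilibrium towards the flavanone.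

**Step 8**
Reactants: 14 (2S)-5,7-bis[(tert-butyldimethylsilyl)oxy]-8-(3-methylbut-2-en-1-yl)-2-{4-[(3-methylbut-2-en-1-yl)oxy]phenyl}chroman-4-one
Product: 15 (2S)-5,7-dihydroxy-8-(3-methylbut-2-en-1-yl)-2-{4-[(3-methylbut-2-en-1-yl)oxy]phenyl}chroman-4-one (target)
Conditions: Et3N·3HF, THF, 0 °C → rt
Reagents that add atoms: none
Why: Fluoride cleavage of aryl silyl ethers in a slightly acidic medium; the liberated phenols stay protonated, so ring opening by retro-oxa-Michael reaction (racemisation at C2) should not start, and the prenyl ether and both alkenes are inert.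

**Compound list**
1 | phloroglucinol | Oc1cc(O)cc(O)c1 | starting material
2 | 3,5-bis[(tert-butyldimethylsilyl)oxy]phenol | CC(C)(C)[Si](C)(C)Oc1cc(O)cc(O[Si](C)(C)C(C)(C)C)c1 | intermediate
3 | 2-methylbut-3-en-2-ol | CC(C)(O)C=C | starting material
4 | tert-butyl 2-methylbut-3-en-2-yl carbonate | CC(C)(C)OC(=O)OC(C)(C)C=C | intermediate
5 | 1,3-bis[(tert-butyldimethylsilyl)oxy]-5-[(2-methylbut-3-en-2-yl)oxy]benzene | C=CC(C)(C)Oc1cc(O[Si](C)(C)C(C)(C)C)cc(O[Si](C)(C)C(C)(C)C)c1 | intermediate
6 | 3,5-bis[(tert-butyldimethylsilyl)oxy]-2-(3-methylbut-2-en-1-yl)phenol | CC(C)=CCc1c(O)cc(O[Si](C)(C)C(C)(C)C)cc1O[Si](C)(C)C(C)(C)C | intermediate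
7 | methyl (E)-4-hydroxycinnamate | COC(=O)/C=C/c1ccc(O)cc1 | starting material
8 | prenyl bromide (1-bromo-3-methylbut-2-ene) | CC(C)=CCBr | starting material
9 | methyl (E)-3-{4-[(3-methylbut-2-en-1-yl)oxy]phenyl}prop-2-enoate | COC(=O)/C=C/c1ccc(OCC=C(C)C)cc1 | intermediate
10 | sodium (E)-3-{4-[(3-methylbut-2-en-1-yl)oxy]phenyl}prop-2-enoate | CC(C)=CCOc1ccc(/C=C/C(=O)[O-])cc1.[Na+] | intermediate
11 | (E)-3-{4-[(3-methylbut-2-en-1-yl)oxy]phenyl}prop-2-enoyl chloride | CC(C)=CCOc1ccc(/C=C/C(=O)Cl)cc1 | intermediate
12 | bromomagnesium 3,5-bis[(tert-butyldimethylsilyl)oxy]-2-(3-methylbut-2-en-1-yl)phenolate | CC(C)=CCc1c(O[Mg]Br)cc(O[Si](C)(C)C(C)(C)C)cc1O[Si](C)(C)C(C)(C)C | intermediate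
13 | (E)-1-{4,6-bis[(tert-butyldimethylsilyl)oxy]-2-hydroxy-3-(3-methylbut-2-en-1-yl)phenyl}-3-{4-[(3-methylbut-2-en-1-yl)oxy]phenyl}prop-2-en-1-one | CC(C)=CCOc1ccc(/C=C/C(=O)c2c(O)c(CC=C(C)C)c(O[Si](C)(C)C(C)(C)C)cc2O[Si](C)(C)C(C)(C)C)cc1 | intermediate
14 | (2S)-5,7-bis[(tert-butyldimethylsilyl)oxy]-8-(3-methylbut-2-en-1-yl)-2-{4-[(3-methylbut-2-en-1-yl)oxy]phenyl}chroman-4-one | CC(C)=CCOc1ccc([C@@H]2CC(=O)c3c(O[Si](C)(C)C(C)(C)C)cc(O[Si](C)(C)C(C)(C)C)c(CC=C(C)C)c3O2)cc1 | intermediate
15 | (2S)-5,7-dihydroxy-8-(3-methylbut-2-en-1-yl)-2-{4-[(3-methylbut-2-en-1-yl)oxy]phenyl}chroman-4-one | CC(C)=CCOc1ccc([C@@H]2CC(=O)c3c(O)cc(O)c(CC=C(C)C)c3O2)cc1 | target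

**Total step count:** 8
**Longest linear sequence:** 5 steps (1 → 3 → 4 → 7 → 8)

**Steps most likely to fail**

**Step 7.**
- What may go wrong: O-acylation may outrun the templated C-acylation. Residual magnesium halide may inhibit the catalyst. Closure of the p-alkoxy-deactivated enone may be slow and reversible, which would erode the facial selectivity.
- Fallback: it sets out from 6 and 11 and comes back at 14. Deliberate O-acylation (Et3N, cat. DMAP, CH2Cl2) gives the aryl cinnamate F1. A photo-Fries rearrangement (about 300 nm, degassed cyclohexane) moves the acyl group to the only open ortho carbon and gives chalcone 13, which is now isolated. An achiral amine (DABCO, toluene) closes it to the racemic flavanone F2. A kinetic resolution by Noyori-type asymmetric transfer hydrogenation (Rh– or Ru–TsDPEN, HCO2H/Et3N) then reduces the (2R)-ketone to the cis-(2R,4R)-flavan-4-ol F3. The (2S)-ketone 14 is left unreacted and is separated by chromatography.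

**Step 3.**
- What may go wrong: the phenoxide may attack the unsubstituted allyl terminus, or a ring carbon may be allylated. Palladium may also isomerise the tertiary ether to the linear ether with time.
- Fallback: it sets out from 2 and comes back at 5. Copper-catalysed O-propargylation with 3-chloro-3-methylbut-1-yne (CuCl2 cat., DBU, dry MeCN, 0 °C) gives the 1,1-dimethylpropargyl ether F4. In this reaction the tertiary C–O bond forms with no allyl terminus to choose from. Lindlar semihydrogenation (H2, Lindlar catalyst, quinoline, EtOAc) then gives 5.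

**Step 8.**
- What may go wrong: once the acidic 7-OH is set free, ring opening and reclosure through the phenoxide may cause loss of configuration at C2. Cleavage of the more hindered silyl ether may also be incomplete.
- Fallback: it sets out from 14 and comes back at 15. It exchanges the protecting groups instead of unmasking them directly. Fluoride cleavage in the presence of acetic anhydride (KF, Ac2O, DMF, rt) traps each phenoxide at once and gives the (2S)-5,7-diacetate F5. Neutral deacetylation of aromatic acetates (NH4OAc, aq. MeOH, rt) then frees 15.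

**Further compounds**
F1 | step 7 | 3,5-bis[(tert-butyldimethylsilyl)oxy]-2-(3-methylbut-2-en-1-yl)phenyl (E)-3-{4-[(3-methylbut-2-en-1-yl)oxy]phenyl}prop-2-enoate | CC(C)=CCOc1ccc(/C=C/C(=O)Oc2cc(O[Si](C)(C)C(C)(C)C)cc(O[Si](C)(C)C(C)(C)C)c2CC=C(C)C)cc1
F2 | step 7 | rac-5,7-bis[(tert-butyldimethylsilyl)oxy]-8-(3-methylbut-2-en-1-yl)-2-{4-[(3-methylbut-2-en-1-yl)oxy]phenyl}chroman-4-one | CC(C)=CCOc1ccc(C2CC(=O)c3c(O[Si](C)(C)C(C)(C)C)cc(O[Si](C)(C)C(C)(C)C)c(CC=C(C)C)c3O2)cc1
F3 | step 7 | (2R,4R)-5,7-bis[(tert-butyldimethylsilyl)oxy]-8-(3-methylbut-2-en-1-yl)-2-{4-[(3-methylbut-2-en-1-yl)oxy]phenyl}chroman-4-ol | CC(C)=CCOc1ccc([C@H]2C[C@@H](O)c3c(O[Si](C)(C)C(C)(C)C)cc(O[Si](C)(C)C(C)(C)C)c(CC=C(C)C)c3O2)cc1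
F4 | step 3 | 1,3-bis[(tert-butyldimethylsilyl)oxy]-5-[(2-methylbut-3-yn-2-yl)oxy]benzene | C#CC(C)(C)Oc1cc(O[Si](C)(C)C(C)(C)C)cc(O[Si](C)(C)C(C)(C)C)c1
F5 | step 8 | (2S)-8-(3-methylbut-2-en-1-yl)-2-{4-[(3-methylbut-2-en-1-yl)oxy]phenyl}-4-oxochroman-5,7-diyl diacetate | CC(C)=CCOc1ccc([C@@H]2CC(=O)c3c(OC(C)=O)cc(OC(C)=O)c(CC=C(C)C)c3O2)cc1
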